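**Retrosynthetic overview**

1. Target 25 is an 8-aryloxy-5,7-dihydroxy-4'-methoxyflavone whose aryl group is ring B of an apigenin unit. The last step frees the four hydroxyls (three benzyl ethers and the chelated 5-methyl ether) with BCl3.
2. Both pyranone rings are cut at C2–C3 into an o-hydroxyacetophenone and an aroyl chloride (1,3-diketone, then cyclodehydration). The apigenin unit comes from benzoic acid 18 and acetophenone 20, the methoxyflavone unit from acetophenone 13 and 4-methoxybenzoyl chloride 14.
3. The strategy rests on ring A of the methoxyflavone unit (C4a, C5, C6, C7, C8, C8a). Its oxygens on C5, C7 and C8a and the diaryl ether oxygen on C8 make it a 2-aryloxyphloroglucinol, that is 5-methoxyresorcinol 10 with the ether between the two hydroxyls.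
4. Ring A is closed from open chain 8 by a Claisen carbocyclisation (chain C6, the future C8, onto the ester carbon). Chain 8 comes from aryloxyacetyl chloride 5 and the dienolate of 6.
5. Ring order: ring A (step 5), pyranone ring of the methoxyflavone unit (step 9), pyranone ring of the apigenin unit (step 13). The other three benzene rings are bought.

Key step: step 5

Remark: the target has no stereocentre; the only stereo element on the route is the E enol ether of 6 and 8, which equilibrates under the basic conditions of step 5.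

**Route**

Step 1
Reactants: 1 methyl 4-hydroxybenzoate; 2 tert-butyl bromoacetate
Product: 3 tert-butyl 2-[4-(methoxycarbonyl)phenoxy]acetate
Conditions: K2CO3, acetone, reflux
Reagents that add atoms: none
Why: Williamson ether synthesis; the phenoxide displaces the activated primary bromide and neither ester is touched by carbonate.

Step 2
Reactants: 3 tert-butyl 2-[4-(methoxycarbonyl)phenoxy]acetate
Product: 4 2-[4-(methoxycarbonyl)phenoxy]acetic acid
Conditions: CF3CO2H, CH2Cl2, rt
Reagents that add atoms: none
Why: Acidolysis of the tert-butyl ester through the tert-butyl cation should leave the methyl benzoate and the aryl ether intact.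

Step 3
Reactants: 4 2-[4-(methoxycarbonyl)phenoxy]acetic acid
Product: 5 methyl 4-(2-chloro-2-oxoethoxy)benzoate
Conditions: (COCl)2, cat. DMF, CH2Cl2, 0 °C to rt; evaporate, use crude
Reagents that add atoms: oxalyl chloride, O=C(Cl)C(=O)Cl
Why: Standard acid chloride formation through the Vilsmeier-type chloroiminium catalyst; it gives an acylating agent far more reactive than the two methyl esters present in step 4.

Step 4
Reactants: 5 methyl 4-(2-chloro-2-oxoethoxy)benzoate; 6 methyl (E)-3-methoxybut-2-enoate
Product: 8 methyl (E)-6-[4-(methoxycarbonyl)phenoxy]-3-methoxy-5-oxohex-2-enoate, via lithium dienolate 7 (not isolated)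
Conditions: 6 and LiN(iPr)2 (2.1 equiv each), THF, −78 °C; then 5, −78 °C; AcOH quench at −78 °C
Reagents that add atoms: none
Why: Vinylogous Claisen acylation: the dienolate, the O-methyl counterpart of an acetoacetate dianion, should be acylated at its terminal (γ) carbon by the acid chloride, the second equivalent removes the acidic C4 proton of the product, and the stable E enol ether (ester cis to the chain) is regenerated.

Step 5
Reactants: 8 methyl (E)-6-[4-(methoxycarbonyl)phenoxy]-3-methoxy-5-oxohex-2-enoate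
Product: 10 methyl 4-(2,6-dihydroxy-4-methoxyphenoxy)benzoate, via cyclohexenedione tautomer 9 (not isolated)
Conditions: NaOMe (4 equiv), MeOH, reflux, under Ar; then aq. HCl
Reagents that add atoms: none
Why: Methoxide deprotonates 8 reversibly; the enolate at C6 (the carbon between the ketone and the aryloxy oxygen) adds to the C1 ester carbonyl, methoxide leaves, and the 2-aryloxy-5-methoxycyclohex-4-ene-1,3-dione 9 enolises to resorcinol 10, whose phenoxide is withdrawn from every equilibrium. The closest known reaction type is the biomimetic Claisen (Dieckmann-type) carbocyclisation of 3,5-dioxohexanoate and longer β-polyketo esters to phloroglucinols. Ring A closes by a 6-(enolendo)-exo-trig attack, made possible by the E enol ether, which holds C1 and C4 cis on C2=C3 and already carries the future C5 oxygen as its methyl ether. No stereocentre results, because the sp3 carbon of 9 is lost on aromatisation. The step needs acylation of the ketone enolate at carbon and not at oxygen, and reaction at C6 although C4 is more acidic: the 4-methoxy-2-pyranone from O-attack is reopened by methoxide, the C4 enolate has no ring-forming outlet, and only the C6 path ends in an aromatic phenoxide. The benzoate survives because NaOMe in MeOH can only exchange methyl for methyl, and the mirror plane of 10 makes its two free ring positions equivalent, which later fixes the 8-aryloxy pattern.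

Step 6
Reactants: 10 methyl 4-(2,6-dihydroxy-4-methoxyphenoxy)benzoate
Product: 12 methyl 4-(3-acetyl-2,6-dihydroxy-4-methoxyphenoxy)benzoate, via ketiminium chloride 11 (not isolated)
Conditions: MeCN, ZnCl2 (0.3 equiv), HCl gas, Et2O, 0 °C; then H2O/MeOH, 70 °C
Reagents that add atoms: acetonitrile, CC#N; water, O
Why: Houben–Hoesch acylation: the two free positions of the phloroglucinol-type ring are equivalent, each ortho to a hydroxyl and to the methoxy group, the iminium salt blocks a second acylation, and the benzoate ring is too electron-poor to react.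

Step 7
Reactants: 12 methyl 4-(3-acetyl-2,6-dihydroxy-4-methoxyphenoxy)benzoate
Product: 13 methyl 4-[3-acetyl-6-(benzyloxy)-2-hydroxy-4-methoxyphenoxy]benzoate
Conditions: BnBr (1.05 equiv), K2CO3, acetone, 50 °C
Reagents that add atoms: benzyl bromide, BrCc1ccccc1
Why: Williamson alkylation should go to the hydroxyl para to the acetyl group, which is the more acidic and is not hydrogen-bonded, while the ortho hydroxyl stays chelated to the ketone.

Step 8
Reactants: 13 methyl 4-[3-acetyl-6-(benzyloxy)-2-hydroxy-4-methoxyphenoxy]benzoate; 14 4-methoxybenzoyl chloride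
Product: 16 methyl 4-{6-(benzyloxy)-2-hydroxy-4-methoxy-3-[3-(4-methoxyphenyl)-3-oxopropanoyl]phenoxy}benzoate, via dilithium enolate phenolate 15 (not isolated)
Conditions: LiN(SiMe3)2 (3.2 equiv), THF, −78 to −10 °C; then 14, −78 °C to rt; aq. HCl
Reagents that add atoms: none
Why: One-flask variant of the Baker–Venkataraman route: the dilithium enolate phenolate is acylated at carbon by the aroyl chloride to give the 1,3-diketone directly, and the methyl benzoate is inert to the amide base and the enolate at low temperature.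

Step 9
Reactants: 16 methyl 4-{6-(benzyloxy)-2-hydroxy-4-methoxy-3-[3-(4-methoxyphenyl)-3-oxopropanoyl]phenoxy}benzoate
Product: 17 methyl 4-{[7-(benzyloxy)-5-methoxy-2-(4-methoxyphenyl)-4-oxo-4H-chromen-8-yl]oxy}benzoate
Conditions: p-TsOH·H2O (0.2 equiv), toluene, 100 °C
Reagents that add atoms: none
Why: Acid-catalysed cyclodehydration of an o-hydroxyaryl 1,3-diketone: the only free hydroxyl, which sits next to the aryloxy carbon, adds to the anisoyl carbonyl and water is lost, giving the 8-aryloxyflavone.

Step 10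
Reactants: 17 methyl 4-{[7-(benzyloxy)-5-methoxy-2-(4-methoxyphenyl)-4-oxo-4H-chromen-8-yl]oxy}benzoate
Product: 18 4-{[7-(benzyloxy)-5-methoxy-2-(4-methoxyphenyl)-4-oxo-4H-chromen-8-yl]oxy}benzoic acid
Conditions: LiOH·H2O, THF/MeOH/H2O, 40 °C; then 1 M HCl
Reagents that add atoms: lithium hydroxide, [Li+].[OH-]
Why: Saponification of the methyl ester under mild conditions that an alkoxylated flavone should tolerate without opening of its pyranone ring.

Step 11
Reactants: 19 1-(2,4,6-trihydroxyphenyl)ethanone
Product: 20 1-[2,4-bis(benzyloxy)-6-hydroxyphenyl]ethanone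
Conditions: BnBr (2.1 equiv), K2CO3, DMF, rt
Reagents that add atoms: benzyl bromide, BrCc1ccccc1
Why: Williamson alkylation of the para hydroxyl and of one ortho hydroxyl; the remaining ortho hydroxyl is chelated to the ketone and should resist alkylation under these conditions.

Step 12
Reactants: 18 4-{[7-(benzyloxy)-5-methoxy-2-(4-methoxyphenyl)-4-oxo-4H-chromen-8-yl]oxy}benzoic acid; 20 1-[2,4-bis(benzyloxy)-6-hydroxyphenyl]ethanone
Product: 23 1-[2,4-bis(benzyloxy)-6-hydroxyphenyl]-3-(4-{[7-(benzyloxy)-5-methoxy-2-(4-methoxyphenyl)-4-oxo-4H-chromen-8-yl]oxy}phenyl)propane-1,3-dione, via acid chloride 21 (not isolated), via dilithium enolate phenolate 22 (not isolated)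
Conditions: 18, (COCl)2, cat. DMF, CH2Cl2, 0 °C to rt, evaporate; separately 20 (1.2 equiv), LiN(SiMe3)2 (3 equiv per 20), THF, −78 to −10 °C; combine at −78 °C, then to rt; aq. HCl
Reagents that add atoms: none
Why: The same Baker–Venkataraman-type C-acylation as in step 8: the preformed dilithium enolate phenolate of 20 attacks the aroyl chloride faster than anything adds to the fully etherified flavone already present.

Step 13
Reactants: 23 1-[2,4-bis(benzyloxy)-6-hydroxyphenyl]-3-(4-{[7-(benzyloxy)-5-methoxy-2-(4-methoxyphenyl)-4-oxo-4H-chromen-8-yl]oxy}phenyl)propane-1,3-dione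
Product: 24 7-(benzyloxy)-8-{4-[5,7-bis(benzyloxy)-4-oxo-4H-chromen-2-yl]phenoxy}-5-methoxy-2-(4-methoxyphenyl)-4H-chromen-4-one
Conditions: p-TsOH·H2O (0.2 equiv), toluene, 100 °C
Reagents that add atoms: none
Why: Acid-catalysed cyclodehydration of the o-hydroxyaryl 1,3-diketone, as in step 9, closes the second pyranone ring.

Step 14
Reactants: 24 7-(benzyloxy)-8-{4-[5,7-bis(benzyloxy)-4-oxo-4H-chromen-2-yl]phenoxy}-5-methoxy-2-(4-methoxyphenyl)-4H-chromen-4-one
Product: 25 8-[4-(5,7-dihydroxy-4-oxo-4H-chromen-2-yl)phenoxy]-5,7-dihydroxy-2-(4-methoxyphenyl)-4H-chromen-4-one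
Conditions: BCl3 (excess), C6HMe5, CH2Cl2, −78 °C to rt; then H2O
Reagents that add atoms: none
Why: Lewis-acid ether cleavage: BCl3 removes the three benzyl ethers (pentamethylbenzene traps the benzyl cations) and, chelated to the C4 carbonyl, the neighbouring 5-methyl ether, while the 4'-methoxy group has no adjacent carbonyl and should stay.

**Compound list**

1 | methyl 4-hydroxybenzoate | COC(=O)c1ccc(O)cc1 | starting material
2 | tert-butyl bromoacetate | CC(C)(C)OC(=O)CBr | starting material
3 | tert-butyl 2-[4-(methoxycarbonyl)phenoxy]acetate | COC(=O)c1ccc(OCC(=O)OC(C)(C)C)cc1 | intermediate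
4 | 2-[4-(methoxycarbonyl)phenoxy]acetic acid | COC(=O)c1ccc(OCC(=O)O)cc1 | intermediate
5 | methyl 4-(2-chloro-2-oxoethoxy)benzoate | COC(=O)c1ccc(OCC(=O)Cl)cc1 | intermediate
6 | methyl (E)-3-methoxybut-2-enoate | COC(=O)/C=C(\C)OC | starting material
7 | lithium 1,3-dimethoxybuta-1,3-dien-1-olate (lithium dienolate of 6) | [Li+].[O-]C(OC)=CC(=C)OC | intermediate (not isolated)
8 | methyl (E)-6-[4-(methoxycarbonyl)phenoxy]-3-methoxy-5-oxohex-2-enoate | COC(=O)/C=C(/OC)CC(=O)COc1ccc(C(=O)OC)cc1 | intermediate
9 | methyl 4-[(4-methoxy-2,6-dioxocyclohex-3-en-1-yl)oxy]benzoate | COC(=O)c1ccc(OC2C(=O)C=C(OC)CC2=O)cc1 | intermediate (not isolated)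
10 | methyl 4-(2,6-dihydroxy-4-methoxyphenoxy)benzoate | COC(=O)c1ccc(Oc2c(O)cc(OC)cc2O)cc1 | intermediate
11 | 1-{2,4-dihydroxy-6-methoxy-3-[4-(methoxycarbonyl)phenoxy]phenyl}ethaniminium chloride | COC(=O)c1ccc(Oc2c(O)cc(OC)c(C(C)=[NH2+])c2O)cc1.[Cl-] | intermediate (not isolated)
12 | methyl 4-(3-acetyl-2,6-dihydroxy-4-methoxyphenoxy)benzoate | COC(=O)c1ccc(Oc2c(O)cc(OC)c(C(C)=O)c2O)cc1 | intermediate
13 | methyl 4-[3-acetyl-6-(benzyloxy)-2-hydroxy-4-methoxyphenoxy]benzoate | COC(=O)c1ccc(Oc2c(OCc3ccccc3)cc(OC)c(C(C)=O)c2O)cc1 | intermediate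
14 | 4-methoxybenzoyl chloride | COc1ccc(C(Cl)=O)cc1 | starting material
15 | dilithium enolate phenolate of 13 | [Li+].[Li+].COC(=O)c1ccc(Oc2c(OCc3ccccc3)cc(OC)c(C([O-])=C)c2[O-])cc1 | intermediate (not isolated)
16 | methyl 4-{6-(benzyloxy)-2-hydroxy-4-methoxy-3-[3-(4-methoxyphenyl)-3-oxopropanoyl]phenoxy}benzoate | COC(=O)c1ccc(Oc2c(OCc3ccccc3)cc(OC)c(C(=O)CC(=O)c3ccc(OC)cc3)c2O)cc1 | intermediate
17 | methyl 4-{[7-(benzyloxy)-5-methoxy-2-(4-methoxyphenyl)-4-oxo-4H-chromen-8-yl]oxy}benzoate | COC(=O)c1ccc(Oc2c(OCc3ccccc3)cc(OC)c3c(=O)cc(-c4ccc(OC)cc4)oc23)cc1 | intermediate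
18 | 4-{[7-(benzyloxy)-5-methoxy-2-(4-methoxyphenyl)-4-oxo-4H-chromen-8-yl]oxy}benzoic acid | O=C(O)c1ccc(Oc2c(OCc3ccccc3)cc(OC)c3c(=O)cc(-c4ccc(OC)cc4)oc23)cc1 | intermediate
19 | 1-(2,4,6-trihydroxyphenyl)ethanone | CC(=O)c1c(O)cc(O)cc1O | starting material
20 | 1-[2,4-bis(benzyloxy)-6-hydroxyphenyl]ethanone | CC(=O)c1c(O)cc(OCc2ccccc2)cc1OCc1ccccc1 | intermediate
21 | 4-{[7-(benzyloxy)-5-methoxy-2-(4-methoxyphenyl)-4-oxo-4H-chromen-8-yl]oxy}benzoyl chloride | O=C(Cl)c1ccc(Oc2c(OCc3ccccc3)cc(OC)c3c(=O)cc(-c4ccc(OC)cc4)oc23)cc1 | intermediate (not isolated)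
22 | dilithium enolate phenolate of 20 | [Li+].[Li+].C=C([O-])c1c([O-])cc(OCc2ccccc2)cc1OCc1ccccc1 | intermediate (not isolated)
23 | 1-[2,4-bis(benzyloxy)-6-hydroxyphenyl]-3-(4-{[7-(benzyloxy)-5-methoxy-2-(4-methoxyphenyl)-4-oxo-4H-chromen-8-yl]oxy}phenyl)propane-1,3-dione | O=C(CC(=O)c1ccc(Oc2c(OCc3ccccc3)cc(OC)c3c(=O)cc(-c4ccc(OC)cc4)oc23)cc1)c1c(O)cc(OCc2ccccc2)cc1OCc1ccccc1 | intermediate
24 | 7-(benzyloxy)-8-{4-[5,7-bis(benzyloxy)-4-oxo-4H-chromen-2-yl]phenoxy}-5-methoxy-2-(4-methoxyphenyl)-4H-chromen-4-one | COc1ccc(-c2cc(=O)c3c(OC)cc(OCc4ccccc4)c(Oc4ccc(-c5cc(=O)c6c(OCc7ccccc7)cc(OCc7ccccc7)cc6o5)cc4)c3o2)cc1 | intermediate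
25 | 8-[4-(5,7-dihydroxy-4-oxo-4H-chromen-2-yl)phenoxy]-5,7-dihydroxy-2-(4-methoxyphenyl)-4H-chromen-4-one (CNP0295851.0) | COc1ccc(-c2cc(=O)c3c(O)cc(O)c(Oc4ccc(-c5cc(=O)c6c(O)cc(O)cc6o5)cc4)c3o2)cc1 | target

**Step count**

Total: 14 steps. Longest linear sequence: 13 steps (steps 1 to 10 and 12 to 14); step 11 is a one-step side branch.

**Steps most likely to fail**

Step 5 (key step). The ketone enolate may close through oxygen to the 4-methoxy-2-pyranone faster than through carbon, and methoxide may reopen that lactone too slowly. Methoxide may also cleave the C4–C5 bond in a retro-Claisen sense, or enolisation at C6 may be too unfavourable against C4. The fallback takes ring A from an aromatic compound instead of cyclising it. It sets out from compound 19 and comes back at compound 10. Compound 19 is methylated at its para hydroxyl (Me2SO4, 1 equiv, K2CO3, acetone) to 1-(2,6-dihydroxy-4-methoxyphenyl)ethanone F1. Both chelated hydroxyls are then benzylated (BnBr, K2CO3, DMF, 70 °C) to 1-[2,6-bis(benzyloxy)-4-methoxyphenyl]ethanone F2. Baeyer–Villiger oxidation with mCPBA in CH2Cl2, in which the electron-rich aryl group migrates, gives 2,6-bis(benzyloxy)-4-methoxyphenyl acetate F3, and K2CO3 in MeOH frees 2,6-bis(benzyloxy)-4-methoxyphenol F4. Ullmann ether coupling of F4 with purchased methyl 4-iodobenzoate (CuI, picolinic acid, K3PO4, DMSO, 90 °C) gives methyl 4-[2,6-bis(benzyloxy)-4-methoxyphenoxy]benzoate F5. Hydrogenolysis (H2, Pd/C, EtOAc) then gives 10.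

Step 4. The basic dienolate may take a proton from the acid chloride and form an aryloxyketene. It may also be acylated at oxygen or at C2, or the product enolate may be acylated a second time. The fallback makes the chain as its lactone by ether formation and no longer needs a dienolate. It sets out from compound 1 and comes back at compound 8, which is then formed in the flask under the conditions of step 5 and carried on to 10 without isolation. Purchased 4-methoxy-6-methyl-2H-pyran-2-one is brominated at the methyl group (NBS, cat. dibenzoyl peroxide, PhCF3, reflux) to 6-(bromomethyl)-4-methoxy-2H-pyran-2-one F6. Compound 1 is alkylated with F6 (K2CO3, acetone, rt) to methyl 4-[(4-methoxy-2-oxo-2H-pyran-6-yl)methoxy]benzoate F7. NaOMe in MeOH opens the lactone of F7 at its carbonyl; because the ester carbon and C5 are cis in the ring, the opened chain is the E enol ether, that is the enolate of 8.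

Step 14. Benzyl cations may be captured by the electron-rich phloroglucinol rings, the chelation-assisted cleavage of the 5-methyl ether may stay incomplete, or the 4'-methoxy group may be lost slowly during the long exposure needed to finish four cleavages in one flask. The fallback divides the task between two different reactions. It sets out from compound 24 and comes back at compound 25. Hydrogenolysis (H2, Pd/C, THF/MeOH, rt) removes the three benzyl groups without cations and gives 8-[4-(5,7-dihydroxy-4-oxo-4H-chromen-2-yl)phenoxy]-7-hydroxy-5-methoxy-2-(4-methoxyphenyl)-4H-chromen-4-one F8. A short chelation-controlled demethylation of F8 (AlCl3, MeCN, 60 °C; then dilute HCl) should then cleave only the 5-methyl ether and give 25.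

**Further compounds**

F1 | step 5 | 1-(2,6-dihydroxy-4-methoxyphenyl)ethanone | CC(=O)c1c(O)cc(OC)cc1O
F2 | step 5 | 1-[2,6-bis(benzyloxy)-4-methoxyphenyl]ethanone | CC(=O)c1c(OCc2ccccc2)cc(OC)cc1OCc1ccccc1
F3 | step 5 | 2,6-bis(benzyloxy)-4-methoxyphenyl acetate | CC(=O)Oc1c(OCc2ccccc2)cc(OC)cc1OCc1ccccc1
F4 | step 5 | 2,6-bis(benzyloxy)-4-methoxyphenol | COc1cc(OCc2ccccc2)c(O)c(OCc2ccccc2)c1
F5 | step 5 | methyl 4-[2,6-bis(benzyloxy)-4-methoxyphenoxy]benzoate | COC(=O)c1ccc(Oc2c(OCc3ccccc3)cc(OC)cc2OCc2ccccc2)cc1
F6 | step 4 | 6-(bromomethyl)-4-methoxy-2H-pyran-2-one | O=c1cc(OC)cc(CBr)o1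
F7 | step 4 | methyl 4-[(4-methoxy-2-oxo-2H-pyran-6-yl)methoxy]benzoate | O=c1cc(OC)cc(COc2ccc(C(=O)OC)cc2)o1
F8 | step 14 | 8-[4-(5,7-dihydroxy-4-oxo-4H-chromen-2-yl)phenoxy]-7-hydroxy-5-methoxy-2-(4-methoxyphenyl)-4H-chromen-4-one | COc1ccc(-c2cc(=O)c3c(OC)cc(O)c(Oc4ccc(-c5cc(=O)c6c(O)cc(O)cc6o5)cc4)c3o2)cc1
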